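The earlier runs and the new flask are calculated for substances that don't exist; the scatter is artificial.

Start from the end.

| flask | starting complex | leaving ligand | gas | temperature | remark | time |
|---|---|---|---|---|---|---|
| maple | 0.40 M | 7.5 equiv | 200 mM (held) | 35 °C | run made earlier |  |
| noon | 0.40 M | 5.00 equiv | 200 mM (held) | 35 °C |  | 2.0 min |
| summer | 0.40 M | 5.00 equiv | 200 mM (held) | 55 °C |  | 2.0 min |
| spring | 0.40 M | 5.00 equiv | 200 mM (held) | 75 °C |  | 2.0 min |

maple run (percent of the starting complex charged)

| time / s | starting complex / % | complex with two exchanged / % | complex with four exchanged / % | complex with three exchanged / % | side product / % |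
|---|---|---|---|---|---|
| 10.0 | 26 | 4 | 0 | 2 | 60 |
| 15.0 | 11 | 7 | 3 | 3 | 68 |
| 25.0 | 1 | 17 | 1 | 3 | 78 |

(scatter of a reading: 1.5 percentage points)

- at the start none of incoming ligand is dissolved
- the numbers in the tables scatter with a standard deviation of 1.5 percentage points
- steps thought possible: starting complex + incoming ligand -> leaving ligand + complex with one exchanged; complex with one exchanged + incoming ligand -> leaving ligand + complex with two exchanged; leaving ligand + starting complex -> side product; gas <-> incoming ligand; complex with three exchanged + incoming ligand -> leaving ligand + complex with four exchanged; complex with two exchanged + incoming ligand -> leaving ligand + complex with three exchanged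
- the earlier runs do not show what temperature does; that part of a forecast is a guess
- no earlier run changes the charge of leaving ligand; that part of a forecast is a guess

- which of these there is most of at the end, counted by the starting complex in it, noon (side product / complex with three exchanged / complex with two exchanged / complex with four exchanged)
- which of these there is most of at the end, counted by the starting complex in it, summer (side product / complex with three exchanged / complex with two exchanged / complex with four exchanged)
- which of these there is most of at the end, counted by the starting complex in it, spring (side product / complex with three exchanged / complex with two exchanged / complex with four exchanged)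
- the largest of these amounts at the end, in percent of the starting complex charged, noon
- the largest of these amounts at the end, in percent of the starting complex charged, summer
- the largest of these amounts at the end, in percent of the starting complex charged, spring

Starting complex has two ways out: the side step with leaving ligand, or the first exchange with incoming ligand. Of the listed steps one makes side product, and it uses up starting complex, so the end amount of side product is the share that took the side way. In the maple run, the last reading leaves 21.0% on the exchange way against 78% on the side way, a ratio of 3.71 at [leaving ligand] = 3.00 M. If that ratio follows [leaving ligand], noon at 2.00 M has a ratio of 2.48 and a side share of 71.2%.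

But no incoming ligand is dissolved at the start, so the ratio need not hold through the run. The maple readings point that way: starting complex falls at 0.135 s⁻¹ up to 10.0 s, then faster, at 0.217 s⁻¹. We take the first rate as the pseudo-first-order side rate, which gives 0.0449 L mol⁻¹ s⁻¹ per unit of [leaving ligand]. We take the difference, 0.0825 s⁻¹, as the exchange rate once gas has dissolved. The head start, 4.40 s, is the time the side step must run unopposed for maple to end with its 21.0% exchanged. With the same gas held, we keep it for noon, where the side rate is 0.0898 s⁻¹. That gives a side share of 67.7%, lower than the first estimate.

The objection is that the faster rate rests on a reading of 1% with a scatter of 1.5 percentage points. Taking that reading as 0.500% gives 0.263 s⁻¹ as the faster rate and moves the head start to 6.27 s, yet noon still gives 66.5%. The time looks ample, too: for noon the head start plus one time constant of our two rates together comes to 10.2 s, far shorter than 2.0 min. On this reckoning side product leads in noon even if one exchanged form holds the whole remainder.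

Temperature is our guess. If both rates grow by a factor of 2 in summer and of 4 in spring while the head start stays, the ratio holds but the head start counts for more, giving 78.3% and 90.1%.

The forecast names side product in each flask, at 67%, 70% and 73%, noting that “the side rate falls by a third”.

    starting complex + incoming ligand → leaving ligand + complex with one exchanged (k = 0.490 L mol⁻¹ s⁻¹, Ea = 57.0 kJ mol⁻¹)
    complex with one exchanged + incoming ligand → leaving ligand + complex with two exchanged (k = 0.860 L mol⁻¹ s⁻¹, Ea = 46.0 kJ mol⁻¹)
    leaving ligand + starting complex → side product (k = 0.0370 L mol⁻¹ s⁻¹, Ea = 66.0 kJ mol⁻¹)
    gas ⇌ incoming ligand, rate k4*(csat - [incoming ligand]) (kL = 0.140 s⁻¹)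
    complex with three exchanged + incoming ligand → leaving ligand + complex with four exchanged (k = 0.0240 L mol⁻¹ s⁻¹, Ea = 57.0 kJ mol⁻¹)
    complex with two exchanged + incoming ligand → leaving ligand + complex with three exchanged (k = 0.100 L mol⁻¹ s⁻¹, Ea = 45.0 kJ mol⁻¹)
    (constants at 35 °C)

Side product leads in each flask, at 66.1% in noon, 84.3% in summer and 94.3% in spring. In noon it stood at 66.0% after 1.00 min and at 66.1% after 20.0 min. Of the noon charge, our head start of 4.40 s puts 32.6% into side product. For the neighbour with 0.10 M of starting complex and the same equivalents, our constant read from the maple run estimates a side rate of 0.0225 s⁻¹, so the head start gives 28.8%, and that flask holds 27.2%.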